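The runs are calculated from invented constants; scatter was added.

Late in the ochre run the target gains little, 19.6% at 30.0 h and 20.5% at 40.0 h, while the red run is still climbing at 96.0 h.

the same everywhere: starting material 0.10 M
- red: second nucleophile 0.15 M; solid first nucleophile 0.090 M; protic impurity 0.020 M; temperature −5 °C; run made earlier
- ochre: second nucleophile 0.24 M; solid first nucleophile 0.090 M; protic impurity 0.020 M; temperature 10 °C; run made earlier
- alpha: second nucleophile 0.110 M; solid first nucleophile 0.0900 M; protic impurity 0.0200 M; temperature 20 °C; time 30 h
- beta: second nucleophile 0.110 M; solid first nucleophile 0.0900 M; protic impurity 0.0200 M; temperature 0 °C; time 30 h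

- red (time / h: target / %): 20.0: 6.5; 40.0: 12.0; 72.0: 19.8; 96.0: 24.2
- ochre (time / h: target / %): 10.0: 10.5; 20.0: 16.0; 30.0: 19.6; 40.0: 20.5

(scatter of a reading: 0.3 percentage points)

- which flask leads in amount of target, in percent of the starting material charged ("all alike" within 1.5 percentage points) (alpha / beta / all alike)
- how much target is there at the end, in percent of the starting material charged: alpha
- how much target is there at the end, in percent of the starting material charged: beta

- at the start none of the solid first nucleophile is in solution

Both rises read as a pseudo-first-order approach to a plateau. The gains over two equal intervals give, as readings with their scatter, the constant k: 0.0647 h⁻¹ for ochre and 0.00835 h⁻¹ for red, with plateaus read near 22.1% and 42.2%.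

The bench rule of doubling per 10 K, read with the charges held, halves the ochre constant for beta and gives k·t = 0.970. That rule stops here: it allows under 3 between the two runs, but the readings give a ratio of 7.75, although the second nucleophile differs too.

Interpolating on the readings instead gives 0.0165 h⁻¹ for beta, so N = 0.496, the turnover count, time over time constant. By this reckoning beta stands at 39.1% of its plateau after 30 h. Alpha, extrapolated beyond both runs to 0.253 h⁻¹, has N = 7.59, which the same reckoning counts as being at its plateau. For beta to lead on this reckoning, its plateau must stand 2.56 times over alpha's. The plateau read for red stands 1.91 times over the one read for ochre across a narrower temperature gap, with the second nucleophile differing as well, so this reckoning calls the lead close.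

The forecast names beta as leader, with alpha at 8.5% and beta at 11%: “Beta probably leads narrowly”.

The simulation has beta ahead, with alpha at 12.0% and beta at 16.6%, which is 5.6 percentage points over the forecast for beta. Beta has converted 56.3% of its starting material by then, and at 300 h its target stands at 40.0%. The ratio of beta's target to alpha's at that late time is thus 3.33 against the 2.56 required, and beta's 41.5% of that late value after 30 h lies beside the reckoned 39.1%.

    intermediate → side product (k = 3.90 × 10⁻⁶ s⁻¹, Ea = 100 kJ mol⁻¹)
    first nucleophile + intermediate → target (k = 0.00930 M⁻¹ s⁻¹, Ea = 63.0 kJ mol⁻¹)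
    starting material + protic impurity → quenched substrate (k = 3.80 × 10⁻⁴ M⁻¹ s⁻¹, Ea = 57.0 kJ mol⁻¹)
    intermediate → solvolysis product (k = 4.70 × 10⁻⁵ s⁻¹, Ea = 89.0 kJ mol⁻¹)
    starting material → intermediate (k = 5.40 × 10⁻⁶ s⁻¹, Ea = 91.0 kJ mol⁻¹)
    second nucleophile + intermediate → other capture product (k = 3.80 × 10⁻⁴ M⁻¹ s⁻¹, Ea = 63.0 kJ mol⁻¹)
    solid first nucleophile ⇌ first nucleophile, rate k7*(cs7 - [first nucleophile]) while solid is left; crystals form when [first nucleophile] > cs7 (solubility = 12.0 mM, k = 6.70 × 10⁻⁵ s⁻¹)
    (constants at 0 °C)

Beta read at 5.0 d has N = 1.98, so 86.2% of the plateau, or 34.5% target. The simulation gives 35.9%.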